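The runs are calculated from invented constants, and the scatter is random.

Count the amounts first: 32 mM of each substrate, 2.00 equiv of coupling partner and 2.1 mol% of free catalyst, stirred for 3.0 min.

| flask | left-handed substrate | right-handed substrate | coupling partner | free catalyst | remark | time |
|---|---|---|---|---|---|---|
| Tuesday's | 16 mM | 16 mM | 2 equiv | 2.1 mol% | run made earlier |  |
| Sunday's | 64 mM | 64 mM | 2 equiv | 2.1 mol% | run made earlier |  |
| Saturday's | 32 mM | 32 mM | 1 equiv | 2.1 mol% | run made earlier |  |
| flask | 32 mM | 32 mM | 2.00 equiv | 2.1 mol% |  | 3.0 min |

| run | time / min | left-handed product / % | right-handed product / % | left-handed substrate / % |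
|---|---|---|---|---|
| Tuesday's | 0.417 | 0 | 1.1 | 49.1 |
| Tuesday's | 0.833 | 0.8 | 0.9 | 49.7 |
| Tuesday's | 1.33 | 0.3 | 0.7 | 48.5 |
| Tuesday's | 1.50 | 0.4 | 0.4 | 49.9 |
| Tuesday's | 2.00 | 0.2 | 1.9 | 49.1 |
| Tuesday's | 2.50 | 0.6 | 2.0 | 48.1 |
| Tuesday's | 3.00 | 2.2 | 2.0 | 46.3 |
| Sunday's | 0.417 | 4.0 | 0.9 | 47.0 |
| Sunday's | 0.833 | 3.9 | 3.8 | 45.5 |
| Sunday's | 1.33 | 6.9 | 3.1 | 44.9 |
| Sunday's | 1.50 | 8.7 | 3.9 | 43.7 |
| Sunday's | 2.00 | 9.9 | 4.9 | 40.2 |
| Sunday's | 2.50 | 9.7 | 6.6 | 38.9 |
| Sunday's | 3.00 | 14.7 | 9.1 | 38.5 |
| Saturday's | 0.250 | 0 | 0.7 | 48.8 |
| Saturday's | 0.417 | 0.9 | 0.2 | 49.8 |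
| Saturday's | 0.833 | 1.2 | 1.3 | 48.7 |
| Saturday's | 1.50 | 1.4 | 1.0 | 47.8 |
| Saturday's | 3.00 | 4.7 | 0.4 | 48.7 |

(standard deviation of a reading: 1 percentage point)

- free catalyst is single-handed; left-handed substrate and right-handed substrate are mirror images of each other, charged as a racemate, each of them at the stated concentration
- an excess is the difference of the two amounts in percent of their sum
- an excess is below zero if the other one leads

- excess of left-handed product over right-handed product in the product at 20 s
- excess of left-handed product over right-handed product in the product at 3.0 min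
- part of the left-handed substrate and right-handed substrate charged together that has reacted at 3.0 min

Reckon with little conversion as a correction to a full flask. Sunday's run holds 23.8% product at its last reading and Tuesday's 4.20%, which gives exposures of 0.272 and 0.0429. The flask's 32 mM is the geometric mean of their 16 mM and 64 mM, at the same equivalents, loading and time, so if exposure follows a power of concentration, the flask's exposure is the geometric mean of the two, 0.108. Exposure here means minus the natural logarithm of the fraction of substrate left; in pseudo-first-order loss it is rate constant times time.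

Now solve two extreme flasks from Sunday's run. If coupling partner counts and the catalyst does not, halving the charges cuts exposure to half, so 12.7% reacts. If the catalyst counts in full as well, exposure falls to a quarter, so 6.57% reacts. The real flask should lie between, because Sunday's exposure reads 6.34 times Tuesday's, more than the 4.00 of the first extreme and less than the 16.0 of the second. My own figure for the flask is therefore 10.2%. Hold it loosely, since each reading scatters by 1 percentage point.

The forecast differs from my figure: it expects 9% reacted at 3.0 min (6.5% to 12%), with an excess of left-handed product of 25% at 20 s (0% to 50%) and 25% at 3.0 min (8% to 42%). On the excess it says: “I see no reliable time drift, so I expect the same excess early and late”.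

The flask gives an excess of left-handed product of 32.3% at 20 s and 31.2% at 3.0 min, with 7.91% reacted at 3.0 min.

    free catalyst → spent catalyst (k = 0.00110 s⁻¹)
    coupling partner + free catalyst + right-handed substrate → free catalyst + right-handed product (k = 48.0 M⁻² s⁻¹)
    coupling partner + free catalyst + left-handed substrate → free catalyst + left-handed product (k = 94.0 M⁻² s⁻¹)
    2 free catalyst ⇌ resting dimer, settled at all times (K = 25000 M⁻¹)

The flask's exposure is 0.0824, against the 0.108 I reckoned. Split it by substrate: at 3.00 min the flask keeps 90% of its left-handed substrate, exposure 0.110, and 95% of its right-handed substrate, exposure 0.0559. The neighbouring flask has 8.00 equiv of coupling partner; reckon exposure in proportion to that charge and multiply both exposures by 4.00. That leaves 64.4% of the left-handed substrate and 80.0% of the right-handed substrate. The neighbouring flask keeps 64% of its left-handed substrate and 80% of its right-handed substrate, with 27.8% reacted.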